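**Plan**

1. Locants: ring C1 (ketone), C2 (N), C3, C4 (carbinol), C5 and C6 (oxirane carbons, C6 next to C1); lower chain C1'–C7' counted from C4.
2. The retrosynthesis cuts, in this order, C2'–C3' of the lower triene (Stille), the C2–N enamide bond (copper-catalysed amidation of a 2-iodoenone), then C5–C6 together with C6–O, and last the C3–C4 bond of a dialkynyl carbinol.
3. The enabling feature is the cis-fused C5–C6 oxirane lying α,β to the C1 ketone of the six-membered ring. This is a Darzens retron, so one base treatment of the acyclic (Z)-chloromethyl enone aldehyde 14 closes carbocycle and epoxide together.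
4. Forward: the C1–C6 chain is assembled from (triisopropylsilyl)acetylene, dimethyl oxalate and a chlorohydrin alkyne; ring and oxirane arise together in step 8; the upper trienamide is attached next and the lower dienamide last.
5. Stereochemistry: C4 comes from a catalytic enantioselective alkynylation of an α-ketoester (step 3). C5 and C6 are relayed from C4 in the Darzens closure (oxirane anti to the C4 oxygen). The Z-alkene of 14 comes from Lindlar reduction; all side-chain alkenes are E, from E-configured building blocks, a Horner–Wadsworth–Emmons reaction, syn-hydrostannation and a stereoretentive Stille coupling.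

Key step: step 8

**Remarks**

- Assumption: which antipode of the amino alcohol ligand delivers the 2R carbinol in step 3 is not predicted with confidence for this substrate; both antipodes are made from the commercial enantiomers of 2-amino-1-(4-nitrophenyl)propane-1,3-diol by N,N-dimethylation and primary O-silylation, the one that gives 2R is used, and the absolute configuration would be verified at epoxy enone 17 (for example by anomalous-dispersion X-ray analysis of a crystalline derivative).
- In the bicyclic names, C1 is ring C6, C5 is ring C4 and C6 is ring C5. The carbinol keeps one spatial arrangement from 9 to 36; its descriptor reads R up to 27 and S in 36 only because the ranking of its substituents changes.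

**Route**

Step 1
Reactants: 1 (triisopropylsilyl)acetylene; 2 dimethyl oxalate
Product: 4 methyl 2-oxo-4-(triisopropylsilyl)but-3-ynoate, via lithium (triisopropylsilyl)acetylide 3 (not isolated)
Conditions: n-BuLi, THF, −78 °C; then cannulated into 2 (2 equiv), THF, −78 °C
Reagents that add atoms: none
Why: Acyl substitution of an oxalate diester by a lithium acetylide should stop at the alkynyl α-ketoester, because the tetrahedral adduct persists at −78 °C and inverse addition to excess oxalate suppresses a second addition.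

Step 2
Reactants: 5 chloroacetaldehyde (anhydrous, dried by azeotropic distillation of the commercial aqueous solution); 6 ethynylmagnesium bromide
Product: 8 1-chlorobut-3-yn-2-yl acetate (racemic), via bromomagnesium 1-chlorobut-3-yn-2-olate 7 (not isolated)
Conditions: THF, −78 to −20 °C; then Ac2O, 0 °C
Reagents that add atoms: acetic anhydride CC(=O)OC(C)=O
Why: Grignard 1,2-addition to the aldehyde followed by O-acetylation of the magnesium alkoxide in the same flask should trap the chlorohydrin before it can close to an oxirane; the carbinol is left racemic because it is oxidised to the ketone in step 7.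

Step 3
Reactants: 4 methyl 2-oxo-4-(triisopropylsilyl)but-3-ynoate; 8 1-chlorobut-3-yn-2-yl acetate
Product: 9 methyl (2R)-5-acetoxy-6-chloro-2-hydroxy-2-[(triisopropylsilyl)ethynyl]hex-3-ynoate (mixture of C5 epimers)
Conditions: Zn(OTf)2 (20 mol%), threo-3-(tert-butyldimethylsilyloxy)-2-(dimethylamino)-1-(4-nitrophenyl)propan-1-ol (22 mol%, enantiomer as required for the 2R carbinol), Et3N (30 mol%), toluene, 25–50 °C
Reagents that add atoms: none
Why: In this zinc-catalysed enantioselective alkynylation of an α-ketoester, the acetylide formed in situ from the terminal alkyne should add to the two-point-bound ketoester on the face left open by the chiral zinc amino alkoxide and set the quaternary carbinol (future C4) as R, while the bulky silyl group shields the ynone terminus from conjugate addition.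

Step 4
Reactants: 9 methyl (2R)-5-acetoxy-6-chloro-2-hydroxy-2-[(triisopropylsilyl)ethynyl]hex-3-ynoate
Product: 10 methyl (2R)-5-acetoxy-6-chloro-2-(triethylsilyloxy)-2-[(triisopropylsilyl)ethynyl]hex-3-ynoate
Conditions: Et3SiOTf, 2,6-lutidine, CH2Cl2, −78 to 0 °C
Reagents that add atoms: triethylsilyl trifluoromethanesulfonate CC[Si](CC)(CC)OS(=O)(=O)C(F)(F)F
Why: Silylation with a silyl triflate and a hindered pyridine base is the standard way to cap a tertiary alcohol and leaves the stereocentre, the acetate and the chloride untouched.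

Step 5
Reactants: 10 methyl (2R)-5-acetoxy-6-chloro-2-(triethylsilyloxy)-2-[(triisopropylsilyl)ethynyl]hex-3-ynoate
Product: 11 (2R)-6-chloro-2-(triethylsilyloxy)-2-[(triisopropylsilyl)ethynyl]hex-3-yne-1,5-diol
Conditions: i-Bu2AlH (6 equiv), CH2Cl2, −78 to 0 °C; aq. KNaC4H4O6 (potassium sodium tartrate)
Reagents that add atoms: none
Why: Aluminium hydride reduction should take the methyl ester to the primary alcohol and cleave the acetate in one operation, the covalent aluminium alkoxides and the neutral tartrate work-up keeping the chlorohydrin from closing to an oxirane.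

Step 6
Reactants: 11 (2R)-6-chloro-2-(triethylsilyloxy)-2-[(triisopropylsilyl)ethynyl]hex-3-yne-1,5-diol
Product: 12 (2R,3Z)-6-chloro-2-(triethylsilyloxy)-2-[(triisopropylsilyl)ethynyl]hex-3-ene-1,5-diol
Conditions: H2 (1 atm), Pd/CaCO3 poisoned with Pb(OAc)2 (Lindlar catalyst), quinoline, EtOAc, 20 °C, stopped after 1 equiv of H2
Reagents that add atoms: none
Why: Lindlar semi-hydrogenation delivers both hydrogens to one face of the internal alkyne and should give the Z-alkene, while the alkyne capped by the triisopropylsilyl group is too hindered to bind to the poisoned surface and the alkyl chloride is inert.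

Step 7
Reactants: 12 (2R,3Z)-6-chloro-2-(triethylsilyloxy)-2-[(triisopropylsilyl)ethynyl]hex-3-ene-1,5-diol
Product: 14 (2R,3Z)-6-chloro-5-oxo-2-(triethylsilyloxy)-2-[(triisopropylsilyl)ethynyl]hex-3-enal, via bis(alkoxysulfonium) dichloride 13 (not isolated)
Conditions: (COCl)2 (4 equiv), DMSO (8 equiv), CH2Cl2, −78 °C; 12 added, −78 to −60 °C; then Et3N, −78 to −30 °C; cold NaH2PO4/Na2HPO4 buffer; crude 14 used at once
Reagents that add atoms: none
Why: In a Swern oxidation both hydroxyls are converted into alkoxysulfonium ions before the base is added, so aldehyde and ketone should be released together and the six-membered lactol that a stepwise oxidant would form across the Z-alkene (and oxidise to a lactone) is avoided, the low temperature preserving the Z geometry.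

Step 8
Reactants: 14 (2R,3Z)-6-chloro-5-oxo-2-(triethylsilyloxy)-2-[(triisopropylsilyl)ethynyl]hex-3-enal
Product: 17 (4R,5S,6R)-5,6-epoxy-4-(triethylsilyloxy)-4-[(triisopropylsilyl)ethynyl]cyclohex-2-en-1-one, via lithium chloroenolate 15 (not isolated), via lithium trans-chlorohydrin aldolate 16 (not isolated)
Conditions: LiN(SiMe3)2 (1.05 equiv), THF (0.01 M), −78 °C, then −78 to 0 °C; sat. aq. NH4Cl
Reagents that add atoms: none
Why: The base removes a proton from the chloromethyl group, the only enolisable position (C4 is quaternary and the aldehyde has no α-hydrogen), and the Z-alkene holds chloroenolate 15 next to the aldehyde, so an intramolecular aldol addition forms the C5–C6 bond and, on warming, the alkoxide of 16 displaces the ketone-activated chloride to form the C6–O bond; this is an intramolecular Darzens condensation, the known reaction of an α-chloro ketone enolate with a tethered aldehyde. The cyclohexenone closes by a 6-(enolendo)-exo-trig aldol and the oxirane by a 3-exo-tet substitution, both favoured modes. C5 is set relative to C4 in the aldol: the bulky, non-chelating silyl ether lets the aldehyde adopt the dipole-opposed (Cornforth-type) rotamer with C5=O anti to C4–O, so in the half-chair transition state both oxygens are pseudo-axial and trans, which places the epoxide oxygen anti to the C4 oxygen. C6 is set by the stereoelectronic demand of the closure: only the chlorohydrin with chlorine anti-periplanar to the C5 alkoxide can cyclise, which enforces the cis ring fusion, and the other isomers return through retro-aldol or enolisation at C6. The selectivities needed are therefore site-selective enolisation and the C4-to-C5 relay, secured by the absence of any other acidic C–H bond and by the silyl ether on C4. High dilution and low temperature should hold back intermolecular aldol reaction and Z-to-E isomerisation of the enone.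

Step 9
Reactants: 17 (4R,5S,6R)-5,6-epoxy-4-(triethylsilyloxy)-4-[(triisopropylsilyl)ethynyl]cyclohex-2-en-1-one
Product: 18 (4R,5S,6R)-5,6-epoxy-2-iodo-4-(triethylsilyloxy)-4-[(triisopropylsilyl)ethynyl]cyclohex-2-en-1-one
Conditions: I2, pyridine, DMAP (cat.), CH2Cl2, 0 to 20 °C
Reagents that add atoms: iodine II
Why: Johnson α-iodination of an enone (conjugate addition of the pyridine base at C3, iodination of the resulting enolate at C2, elimination of the base) should place iodine on C2 without touching the three stereocentres or the silylalkyne.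

Step 10
Reactants: 19 (2E)-4-methylpent-2-enal; 20 ethyl (2E)-4-(diethoxyphosphoryl)but-2-enoate (triethyl 4-phosphonocrotonate)
Product: 21 ethyl (2E,4E,6E)-8-methylnona-2,4,6-trienoate
Conditions: LiOH·H2O, 4 Å molecular sieves, THF, reflux
Reagents that add atoms: none
Why: The vinylogous Horner–Wadsworth–Emmons olefination with a stabilised phosphonate should form the new C4–C5 alkene with E geometry and keep the two E-alkenes brought in by the reactants.

Step 11
Reactants: 21 ethyl (2E,4E,6E)-8-methylnona-2,4,6-trienoate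
Product: 22 (2E,4E,6E)-8-methylnona-2,4,6-trienoic acid
Conditions: LiOH, THF/MeOH/H2O, 20 °C; then 1 M HCl to pH 3
Reagents that add atoms: lithium hydroxide [Li+].[OH-]
Why: Saponification of the ethyl ester at room temperature should not disturb the triene geometry.

Step 12
Reactants: 22 (2E,4E,6E)-8-methylnona-2,4,6-trienoic acid
Product: 24 (2E,4E,6E)-8-methylnona-2,4,6-trienamide, via trienoyl imidazolide 23 (not isolated)
Conditions: 1,1'-carbonyldiimidazole, THF, 20 °C; then NH3 (28% aq.), 0 °C
Reagents that add atoms: ammonia N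
Why: Activation as the acyl imidazole and aminolysis with ammonia is a mild amide synthesis in which acyl substitution should outrun conjugate addition to the triene.

Step 13
Reactants: 18 (4R,5S,6R)-5,6-epoxy-2-iodo-4-(triethylsilyloxy)-4-[(triisopropylsilyl)ethynyl]cyclohex-2-en-1-one; 24 (2E,4E,6E)-8-methylnona-2,4,6-trienamide
Product: 25 (2E,4E,6E)-8-methyl-N-[(1R,5R,6S)-2-oxo-5-(triethylsilyloxy)-5-[(triisopropylsilyl)ethynyl]-7-oxabicyclo[4.1.0]hept-3-en-3-yl]nona-2,4,6-trienamide
Conditions: CuI (20 mol%), N,N'-dimethylethylenediamine (40 mol%), Cs2CO3, THF, 50 °C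
Reagents that add atoms: none
Why: The Goldberg-type copper-catalysed N-vinylation of a primary amide under diamine ligation should work here because an α-iodoenone is among the most reactive vinyl iodides, the coupling replacing iodine at the sp2 carbon without involving any stereocentre.

Step 14
Reactants: 25 (2E,4E,6E)-8-methyl-N-[(1R,5R,6S)-2-oxo-5-(triethylsilyloxy)-5-[(triisopropylsilyl)ethynyl]-7-oxabicyclo[4.1.0]hept-3-en-3-yl]nona-2,4,6-trienamide
Product: 26 (2E,4E,6E)-N-[(1R,5R,6S)-5-ethynyl-5-hydroxy-2-oxo-7-oxabicyclo[4.1.0]hept-3-en-3-yl]-8-methylnona-2,4,6-trienamide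
Conditions: Bu4NF, AcOH (1:1), THF, 0 to 20 °C
Reagents that add atoms: none
Why: Fluoride-induced desilylation should cleave both the alkynyl C–Si bond and the tertiary O–Si bond, the acetic acid buffer keeping the liberated tertiary alkoxide protonated so that Payne-type migration of the neighbouring epoxide is not triggered.

Step 15
Reactants: 26 (2E,4E,6E)-N-[(1R,5R,6S)-5-ethynyl-5-hydroxy-2-oxo-7-oxabicyclo[4.1.0]hept-3-en-3-yl]-8-methylnona-2,4,6-trienamide
Product: 27 (2E,4E,6E)-N-[(1R,5R,6S)-5-hydroxy-2-oxo-5-[(E)-2-(tributylstannyl)ethenyl]-7-oxabicyclo[4.1.0]hept-3-en-3-yl]-8-methylnona-2,4,6-trienamide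
Conditions: Bu3SnH (1.2 equiv, slow addition), PdCl2(PPh3)2 (5 mol%), THF, 0 °C
Reagents that add atoms: tributyltin hydride CCCC[SnH](CCCC)CCCC
Why: Palladium-catalysed hydrostannation adds H and Sn syn across the terminal alkyne, the fully substituted propargylic carbon steering tin to the terminus to give the E-alkenylstannane, and insertion of the alkyne should be much faster than reduction of the electron-rich 2-amido enone.

Step 16
Reactants: 28 potassium (1E,3E)-5-oxopenta-1,3-dien-1-olate (glutaconaldehyde potassium salt)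
Product: 29 (2E,4E)-5-bromopenta-2,4-dienal
Conditions: PPh3, Br2, CH2Cl2, 0 °C; then 28, 0 to 20 °C
Reagents that add atoms: bromine BrBr
Why: Deoxybromination of the vinylogous carboxylate with Ph3PBr2 (oxygen activated as an oxyphosphonium ion, bromide added and phosphine oxide expelled) should give the thermodynamically preferred E,E bromodienal.

Step 17
Reactants: 29 (2E,4E)-5-bromopenta-2,4-dienal
Product: 30 (2E,4E)-5-bromopenta-2,4-dienoic acid
Conditions: NaClO2, NaH2PO4, 2-methylbut-2-ene, t-BuOH/H2O, 0 to 20 °C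
Reagents that add atoms: sodium chlorite [Na+].[O-]Cl=O
Why: Pinnick oxidation takes a conjugated aldehyde to the acid without touching the alkenes or the vinyl bromide, the alkene scavenger removing hypochlorite.

Step 18
Reactants: 31 cyclopentane-1,3-dione
Product: 32 2-nitrocyclopentane-1,3-dione
Conditions: fuming HNO3, Et2O, 0 °C
Reagents that add atoms: nitric acid O[N+](=O)[O-]
Why: Electrophilic nitration of the enol of a cyclic 1,3-dione should occur at the doubly activated C2.

Step 19
Reactants: 32 2-nitrocyclopentane-1,3-dione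
Product: 33 2-amino-3-hydroxycyclopent-2-en-1-one hydrochloride
Conditions: H2 (1 atm), Pd/C, HCl, MeOH, 20 °C
Reagents that add atoms: hydrogen chloride Cl
Why: Catalytic hydrogenation reduces the nitro group to the amine, which is trapped as its hydrochloride because the free aminodione condenses with itself.

Step 20
Reactants: 30 (2E,4E)-5-bromopenta-2,4-dienoic acid; 33 2-amino-3-hydroxycyclopent-2-en-1-one hydrochloride
Product: 35 (2E,4E)-5-bromo-N-(2-hydroxy-5-oxocyclopent-1-en-1-yl)penta-2,4-dienamide, via (2E,4E)-5-bromopenta-2,4-dienoyl chloride 34 (not isolated)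
Conditions: (COCl)2, DMF (cat.), CH2Cl2, 0 to 20 °C; concentrated; then 33, Et3N, CH2Cl2, 0 °C
Reagents that add atoms: none
Why: N-acylation of the amine by the acid chloride should give the amide, since nitrogen is the better nucleophile and any O-acylated enol passes its acyl group on to nitrogen.

Step 21
Reactants: 27 (2E,4E,6E)-N-[(1R,5R,6S)-5-hydroxy-2-oxo-5-[(E)-2-(tributylstannyl)ethenyl]-7-oxabicyclo[4.1.0]hept-3-en-3-yl]-8-methylnona-2,4,6-trienamide; 35 (2E,4E)-5-bromo-N-(2-hydroxy-5-oxocyclopent-1-en-1-yl)penta-2,4-dienamide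
Product: 36 (2E,4E,6E)-N-[(1R,5S,6S)-5-hydroxy-5-[(1E,3E,5E)-7-[(2-hydroxy-5-oxocyclopent-1-en-1-yl)amino]-7-oxohepta-1,3,5-trien-1-yl]-2-oxo-7-oxabicyclo[4.1.0]hept-3-en-3-yl]-8-methylnona-2,4,6-trienamide
Conditions: PdCl2(MeCN)2 (10 mol%), DMF, 20 °C, dark, argon
Reagents that add atoms: none
Why: Stille coupling of an alkenylstannane with an alkenyl bromide proceeds with retention at both sp2 carbons and should give the all-E triene under neutral, phosphine-free conditions at room temperature that tolerate the free hydroxyl, the enol and both amide N–H groups.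

**Compound list**

1 | (triisopropylsilyl)acetylene | C#C[Si](C(C)C)(C(C)C)C(C)C | starting material
2 | dimethyl oxalate | COC(=O)C(=O)OC | starting material
3 | lithium (triisopropylsilyl)acetylide | [Li]C#C[Si](C(C)C)(C(C)C)C(C)C | intermediate
4 | methyl 2-oxo-4-(triisopropylsilyl)but-3-ynoate | COC(=O)C(=O)C#C[Si](C(C)C)(C(C)C)C(C)C | intermediate
5 | chloroacetaldehyde | ClCC=O | starting material
6 | ethynylmagnesium bromide | C#C[Mg]Br | starting material
7 | bromomagnesium 1-chlorobut-3-yn-2-olate | ClCC(O[Mg]Br)C#C | intermediate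
8 | 1-chlorobut-3-yn-2-yl acetate (racemic) | CC(=O)OC(CCl)C#C | intermediate
9 | methyl (2R)-5-acetoxy-6-chloro-2-hydroxy-2-[(triisopropylsilyl)ethynyl]hex-3-ynoate (C5 epimers) | CC(=O)OC(CCl)C#C[C@@](O)(C#C[Si](C(C)C)(C(C)C)C(C)C)C(=O)OC | intermediate
10 | methyl (2R)-5-acetoxy-6-chloro-2-(triethylsilyloxy)-2-[(triisopropylsilyl)ethynyl]hex-3-ynoate (C5 epimers) | CC(=O)OC(CCl)C#C[C@@](O[Si](CC)(CC)CC)(C#C[Si](C(C)C)(C(C)C)C(C)C)C(=O)OC | intermediate
11 | (2R)-6-chloro-2-(triethylsilyloxy)-2-[(triisopropylsilyl)ethynyl]hex-3-yne-1,5-diol (C5 epimers) | ClCC(O)C#C[C@@](O[Si](CC)(CC)CC)(C#C[Si](C(C)C)(C(C)C)C(C)C)CO | intermediate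
12 | (2R,3Z)-6-chloro-2-(triethylsilyloxy)-2-[(triisopropylsilyl)ethynyl]hex-3-ene-1,5-diol (C5 epimers) | ClCC(O)/C=C\[C@@](O[Si](CC)(CC)CC)(C#C[Si](C(C)C)(C(C)C)C(C)C)CO | intermediate
13 | bis(alkoxysulfonium) dichloride of 12 (both oxygens carry a dimethylsulfonium group) | C[S+](C)OC(CCl)/C=C\[C@@](O[Si](CC)(CC)CC)(C#C[Si](C(C)C)(C(C)C)C(C)C)CO[S+](C)C.[Cl-].[Cl-] | intermediate
14 | (2R,3Z)-6-chloro-5-oxo-2-(triethylsilyloxy)-2-[(triisopropylsilyl)ethynyl]hex-3-enal | ClCC(=O)/C=C\[C@@](O[Si](CC)(CC)CC)(C#C[Si](C(C)C)(C(C)C)C(C)C)C=O | intermediate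
15 | lithium enolate of 14 at the chloromethyl carbon (enolate geometry not defined) | [Li+].[O-]C(=CCl)/C=C\[C@@](O[Si](CC)(CC)CC)(C#C[Si](C(C)C)(C(C)C)C(C)C)C=O | intermediate
16 | lithium alkoxide of (4R,5R,6S)-6-chloro-5-hydroxy-4-(triethylsilyloxy)-4-[(triisopropylsilyl)ethynyl]cyclohex-2-en-1-one (Cl trans to O5, O5 trans to O4) | O=C1C=C[C@@](O[Si](CC)(CC)CC)(C#C[Si](C(C)C)(C(C)C)C(C)C)[C@@H]([O-])[C@@H]1Cl.[Li+] | intermediate
17 | (4R,5S,6R)-5,6-epoxy-4-(triethylsilyloxy)-4-[(triisopropylsilyl)ethynyl]cyclohex-2-en-1-one, i.e. (1R,5R,6S)-5-(triethylsilyloxy)-5-[(triisopropylsilyl)ethynyl]-7-oxabicyclo[4.1.0]hept-3-en-2-one | O=C1C=C[C@@](O[Si](CC)(CC)CC)(C#C[Si](C(C)C)(C(C)C)C(C)C)[C@H]2O[C@H]21 | intermediate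
18 | (4R,5S,6R)-5,6-epoxy-2-iodo-4-(triethylsilyloxy)-4-[(triisopropylsilyl)ethynyl]cyclohex-2-en-1-one | O=C1C(I)=C[C@@](O[Si](CC)(CC)CC)(C#C[Si](C(C)C)(C(C)C)C(C)C)[C@H]2O[C@H]21 | intermediate
19 | (2E)-4-methylpent-2-enal | CC(C)/C=C/C=O | starting material
20 | ethyl (2E)-4-(diethoxyphosphoryl)but-2-enoate | CCOC(=O)/C=C/CP(=O)(OCC)OCC | starting material
21 | ethyl (2E,4E,6E)-8-methylnona-2,4,6-trienoate | CC(C)/C=C/C=C/C=C/C(=O)OCC | intermediate
22 | (2E,4E,6E)-8-methylnona-2,4,6-trienoic acid | CC(C)/C=C/C=C/C=C/C(=O)O | intermediate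
23 | 1-[(2E,4E,6E)-8-methylnona-2,4,6-trienoyl]imidazole | CC(C)/C=C/C=C/C=C/C(=O)n1ccnc1 | intermediate
24 | (2E,4E,6E)-8-methylnona-2,4,6-trienamide | CC(C)/C=C/C=C/C=C/C(N)=O | intermediate
25 | (2E,4E,6E)-8-methyl-N-[(1R,5R,6S)-2-oxo-5-(triethylsilyloxy)-5-[(triisopropylsilyl)ethynyl]-7-oxabicyclo[4.1.0]hept-3-en-3-yl]nona-2,4,6-trienamide | CC(C)/C=C/C=C/C=C/C(=O)NC1=C[C@@](O[Si](CC)(CC)CC)(C#C[Si](C(C)C)(C(C)C)C(C)C)[C@H]2O[C@H]2C1=O | intermediate
26 | (2E,4E,6E)-N-[(1R,5R,6S)-5-ethynyl-5-hydroxy-2-oxo-7-oxabicyclo[4.1.0]hept-3-en-3-yl]-8-methylnona-2,4,6-trienamide | CC(C)/C=C/C=C/C=C/C(=O)NC1=C[C@@](O)(C#C)[C@H]2O[C@H]2C1=O | intermediate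
27 | (2E,4E,6E)-N-[(1R,5R,6S)-5-hydroxy-2-oxo-5-[(E)-2-(tributylstannyl)ethenyl]-7-oxabicyclo[4.1.0]hept-3-en-3-yl]-8-methylnona-2,4,6-trienamide | CC(C)/C=C/C=C/C=C/C(=O)NC1=C[C@@](O)(/C=C/[Sn](CCCC)(CCCC)CCCC)[C@H]2O[C@H]2C1=O | intermediate
28 | potassium (1E,3E)-5-oxopenta-1,3-dien-1-olate | [K+].[O-]/C=C/C=C/C=O | starting material
29 | (2E,4E)-5-bromopenta-2,4-dienal | Br/C=C/C=C/C=O | intermediate
30 | (2E,4E)-5-bromopenta-2,4-dienoic acid | Br/C=C/C=C/C(=O)O | intermediate
31 | cyclopentane-1,3-dione | O=C1CCC(=O)C1 | starting material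
32 | 2-nitrocyclopentane-1,3-dione | O=C1CCC(=O)C1[N+](=O)[O-] | intermediate
33 | 2-amino-3-hydroxycyclopent-2-en-1-one hydrochloride | Cl.NC1=C(O)CCC1=O | intermediate
34 | (2E,4E)-5-bromopenta-2,4-dienoyl chloride | Br/C=C/C=C/C(Cl)=O | intermediate
35 | (2E,4E)-5-bromo-N-(2-hydroxy-5-oxocyclopent-1-en-1-yl)penta-2,4-dienamide | Br/C=C/C=C/C(=O)NC1=C(O)CCC1=O | intermediate
36 | (2E,4E,6E)-N-[(1R,5S,6S)-5-hydroxy-5-[(1E,3E,5E)-7-[(2-hydroxy-5-oxocyclopent-1-en-1-yl)amino]-7-oxohepta-1,3,5-trien-1-yl]-2-oxo-7-oxabicyclo[4.1.0]hept-3-en-3-yl]-8-methylnona-2,4,6-trienamide | CC(C)/C=C/C=C/C=C/C(=O)NC1=C[C@@](O)(/C=C/C=C/C=C/C(=O)NC2=C(O)CCC2=O)[C@H]2O[C@H]2C1=O | target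

**Totals**

Total step count: 21
Longest linear sequence: 12 steps (steps 1, 3 to 9, 13 to 15 and 21)

**Steps most likely to fail**

Step 8 (Darzens closure). After the aldol addition the C5 alkoxide may take the triethylsilyl group from the neighbouring C4 oxygen, or the enolate may react between molecules, before the oxirane closes. Attack on the other face of the aldehyde would lead to the syn epoxide. The fallback sets out from 14 and comes back at 17. The chloride is exchanged for a sulfonium leaving group: Me2S and NaI (cat.) in acetone should convert 14 into the dimethylsulfonium chloride F1. K2CO3 in MeCN at 0 °C then generates the keto-stabilised sulfur ylide, which adds to the aldehyde and collapses to 17 with loss of dimethyl sulfide (sulfur-ylide epoxidation). No strong base and no long-lived alkoxide are involved, and reversible betaine formation allows the same anti selection.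

Step 3 (enantioselective alkynylation). Uncatalysed addition to the very electrophilic alkynyl ketoester, or weak facial discrimination between its two flanks, would erode the enantiomeric purity, and the sense of induction is not established for this substrate. The fallback sets out from 4 and 8 and comes back at 17; it replaces asymmetric catalysis by resolution. The addition is run without the chiral ligand (Zn(OTf)2, Et3N, toluene) to give the racemic adduct F2. This is carried through the unchanged steps 4 to 7 as the racemic silyl ether F3, the racemic diyne diol F4, the racemic (Z)-ene diol F5, its bis(alkoxysulfonium) salt F6 and the racemic chloro enone aldehyde F7. Under the conditions of step 8, F7 passes through the racemic chloroenolate F8 and the racemic aldolate F9 to the racemic epoxy enone F10. F10 is rigid, absorbs in the ultraviolet and carries one set of three linked stereocentres; it is separated by preparative chromatography on a polysaccharide-based chiral stationary phase into 17 and the antipodal epoxy enone F11, which is set aside.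

Step 13 (amidation). The weakly nucleophilic polyene amide may couple slowly, leaving the epoxy iodoenone exposed to carbonate at 50 °C, where epoxide opening and loss of iodine can compete. The fallback sets out from 18 and comes back at 25; the amide bond is made by acylation instead. Copper-catalysed coupling of 18 with tert-butyl carbamate (CuI, N,N'-dimethylethylenediamine, Cs2CO3, THF, 35 °C), a far better partner in this reaction, should give the tert-butyl enecarbamate F12. Its lithium salt (LiN(SiMe3)2, THF, −78 °C) is acylated with (2E,4E,6E)-8-methylnona-2,4,6-trienoyl chloride F13, made from acid 22 with oxalyl chloride, to give the N-Boc imide F14. Mg(ClO4)2 (cat.) in MeCN then removes the tert-butoxycarbonyl group selectively from the imide nitrogen and delivers 25.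

Further compounds
F1 | step 8 | [(3Z,5R)-5-formyl-2-oxo-5-(triethylsilyloxy)-7-(triisopropylsilyl)hept-3-en-6-yn-1-yl]dimethylsulfonium chloride | C[S+](C)CC(=O)/C=C\[C@@](O[Si](CC)(CC)CC)(C#C[Si](C(C)C)(C(C)C)C(C)C)C=O.[Cl-]
F2 | step 3 | methyl 5-acetoxy-6-chloro-2-hydroxy-2-[(triisopropylsilyl)ethynyl]hex-3-ynoate (racemic at C2, C5 epimers) | CC(=O)OC(CCl)C#CC(O)(C#C[Si](C(C)C)(C(C)C)C(C)C)C(=O)OC
F3 | step 3 | methyl 5-acetoxy-6-chloro-2-(triethylsilyloxy)-2-[(triisopropylsilyl)ethynyl]hex-3-ynoate (racemic at C2, C5 epimers) | CC(=O)OC(CCl)C#CC(O[Si](CC)(CC)CC)(C#C[Si](C(C)C)(C(C)C)C(C)C)C(=O)OC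
F4 | step 3 | 6-chloro-2-(triethylsilyloxy)-2-[(triisopropylsilyl)ethynyl]hex-3-yne-1,5-diol (racemic at C2, C5 epimers) | ClCC(O)C#CC(O[Si](CC)(CC)CC)(C#C[Si](C(C)C)(C(C)C)C(C)C)CO
F5 | step 3 | (3Z)-6-chloro-2-(triethylsilyloxy)-2-[(triisopropylsilyl)ethynyl]hex-3-ene-1,5-diol (racemic at C2, C5 epimers) | ClCC(O)/C=C\C(O[Si](CC)(CC)CC)(C#C[Si](C(C)C)(C(C)C)C(C)C)CO
F6 | step 3 | bis(alkoxysulfonium) dichloride of F5 | C[S+](C)OC(CCl)/C=C\C(O[Si](CC)(CC)CC)(C#C[Si](C(C)C)(C(C)C)C(C)C)CO[S+](C)C.[Cl-].[Cl-]
F7 | step 3 | (3Z)-6-chloro-5-oxo-2-(triethylsilyloxy)-2-[(triisopropylsilyl)ethynyl]hex-3-enal (racemic) | ClCC(=O)/C=C\C(O[Si](CC)(CC)CC)(C#C[Si](C(C)C)(C(C)C)C(C)C)C=O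
F8 | step 3 | lithium enolate of F7 at the chloromethyl carbon (racemic) | [Li+].[O-]C(=CCl)/C=C\C(O[Si](CC)(CC)CC)(C#C[Si](C(C)C)(C(C)C)C(C)C)C=O
F9 | step 3 | lithium alkoxide of racemic (4R*,5R*,6S*)-6-chloro-5-hydroxy-4-(triethylsilyloxy)-4-[(triisopropylsilyl)ethynyl]cyclohex-2-en-1-one | O=C1C=C[C@@](O[Si](CC)(CC)CC)(C#C[Si](C(C)C)(C(C)C)C(C)C)[C@@H]([O-])[C@@H]1Cl.O=C1C=C[C@](O[Si](CC)(CC)CC)(C#C[Si](C(C)C)(C(C)C)C(C)C)[C@H]([O-])[C@H]1Cl.[Li+].[Li+]
F10 | step 3 | racemic (4R*,5S*,6R*)-5,6-epoxy-4-(triethylsilyloxy)-4-[(triisopropylsilyl)ethynyl]cyclohex-2-en-1-one | O=C1C=C[C@@](O[Si](CC)(CC)CC)(C#C[Si](C(C)C)(C(C)C)C(C)C)[C@H]2O[C@H]21.O=C1C=C[C@](O[Si](CC)(CC)CC)(C#C[Si](C(C)C)(C(C)C)C(C)C)[C@@H]2O[C@@H]21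
F11 | step 3 | (4S,5R,6S)-5,6-epoxy-4-(triethylsilyloxy)-4-[(triisopropylsilyl)ethynyl]cyclohex-2-en-1-one | O=C1C=C[C@](O[Si](CC)(CC)CC)(C#C[Si](C(C)C)(C(C)C)C(C)C)[C@@H]2O[C@@H]21
F12 | step 13 | tert-butyl N-[(1R,5R,6S)-2-oxo-5-(triethylsilyloxy)-5-[(triisopropylsilyl)ethynyl]-7-oxabicyclo[4.1.0]hept-3-en-3-yl]carbamate | CC(C)(C)OC(=O)NC1=C[C@@](O[Si](CC)(CC)CC)(C#C[Si](C(C)C)(C(C)C)C(C)C)[C@H]2O[C@H]2C1=O
F13 | step 13 | (2E,4E,6E)-8-methylnona-2,4,6-trienoyl chloride | CC(C)/C=C/C=C/C=C/C(Cl)=O
F14 | step 13 | tert-butyl N-[(2E,4E,6E)-8-methylnona-2,4,6-trienoyl]-N-[(1R,5R,6S)-2-oxo-5-(triethylsilyloxy)-5-[(triisopropylsilyl)ethynyl]-7-oxabicyclo[4.1.0]hept-3-en-3-yl]carbamate | CC(C)/C=C/C=C/C=C/C(=O)N(C(=O)OC(C)(C)C)C1=C[C@@](O[Si](CC)(CC)CC)(C#C[Si](C(C)C)(C(C)C)C(C)C)[C@H]2O[C@H]2C1=O
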